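The route disconnects C1–C8a of ring B (isochromene numbering). It exploits the fact that C7 of ring A sits between the C6 and C8 carbonyls, so a 2-methyl-2-stearoyloxycyclohexane-1,3-dione is a prochiral ring A whose C7 becomes stereogenic only when one flanking α-carbon (future C8a) is functionalised. In one operation a formate tethered through the C3 oxygen is attacked by one of the two diastereotopic enolates. This forms C1–C8a, closes ring B as the C1=C8a enol ether after dehydration, and lets the (R)-C3 centre fix C4a and thereby C7. The precursor is the cis-2-acyloxy-5-[(R)-2-formyloxypropyl]dione; a final C4a–C5 desaturation gives the target.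

Key step: step 8

Assumption: the bicyclic core is numbered as an isochromene (C1, O2, C3, C4, C4a, C5–C8, C8a), the target is read as (3R,7R), and "cis" for the diones means that the C2 oxygen substituent and the C5 side chain lie on the same ring face.

Step 1
Reactants: 1 (R)-pent-4-en-2-ol
Product: 2 (R)-4-(benzyloxy)pent-1-ene
Conditions: NaH, BnBr, TBAI (cat.), THF, 0 °C → rt
Reagents that add atoms: benzyl bromide, BrCc1ccccc1
Why: Williamson ether synthesis at oxygen leaves the carbinol stereocentre (future C3) untouched, and the benzyl ether is chosen because it should survive the ethoxide, hydroxide and hot acid of step 3 and come off later under neutral hydrogenolysis.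

Step 2
Reactants: 2 (R)-4-(benzyloxy)pent-1-ene; 3 ethyl vinyl ketone (pent-1-en-3-one)
Product: 4 (R,E)-7-(benzyloxy)oct-4-en-3-one
Conditions: Hoveyda–Grubbs II (3 mol %), 3 (3 equiv), CH2Cl2, 40 °C
Reagents that add atoms: none
Why: Olefin cross-metathesis of a readily homodimerising terminal alkene with an electron-poor vinyl ketone should give the cross product selectively as the E-enone, and the ethyl ketone already carries the carbon that becomes the C7 methyl.

Step 3
Reactants: 4 (R,E)-7-(benzyloxy)oct-4-en-3-one; 5 diethyl malonate
Product: 9 5-[(2R)-2-(benzyloxy)propyl]-2-methylcyclohexane-1,3-dione, via Michael adduct 6 (not isolated), via cyclic keto ester 7 (not isolated), via keto acid 8 (not isolated)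
Conditions: NaOEt (0.1 equiv), EtOH, 0 °C → rt; NaOEt (1.2 equiv), reflux; 2 M NaOH, reflux; HCl (pH 2), 80 °C
Reagents that add atoms: none
Why: Michael addition of the malonate anion, Claisen (Dieckmann-type) condensation of the ethyl-ketone CH2 onto a malonate ester, saponification and decarboxylation form the classical annulation to 5-substituted 2-methylcyclohexane-1,3-diones, with the Michael step run cold under catalytic base so that the δ-benzyloxy group is not lost by vinylogous elimination; C5 of 9 is not a stereocentre.

Step 4
Reactants: 9 5-[(2R)-2-(benzyloxy)propyl]-2-methylcyclohexane-1,3-dione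
Product: 10 cis-5-[(2R)-2-(benzyloxy)propyl]-2-hydroxy-2-methylcyclohexane-1,3-dione
Conditions: DMDO (1.1 equiv), acetone/CH2Cl2, 0 °C; chromatography
Reagents that add atoms: dimethyldioxirane, CC1(C)OO1
Why: α-Hydroxylation of the dione enol by dimethyldioxirane (enol epoxidation and ring opening) should deliver oxygen axially to C2 on the face opposite the out-of-plane C5, which with the side chain equatorial places the hydroxyl cis to it; the minor trans isomer is removed by chromatography.

Step 5
Reactants: 10 cis-5-[(2R)-2-(benzyloxy)propyl]-2-hydroxy-2-methylcyclohexane-1,3-dione; 11 stearoyl chloride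
Product: 12 cis-4-[(2R)-2-(benzyloxy)propyl]-1-methyl-2,6-dioxocyclohexyl octadecanoate
Conditions: pyridine, DMAP (cat.), CH2Cl2, 0 °C → rt
Reagents that add atoms: none
Why: DMAP-catalysed acylation through the acylpyridinium ion is the standard esterification of a hindered tertiary ketol flanked by two carbonyls, and the weak base should avoid α-ketol rearrangement while leaving the C2 configuration untouched.

Step 6
Reactants: 12 cis-4-[(2R)-2-(benzyloxy)propyl]-1-methyl-2,6-dioxocyclohexyl octadecanoate
Product: 13 cis-4-[(2R)-2-hydroxypropyl]-1-methyl-2,6-dioxocyclohexyl octadecanoate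
Conditions: H2 (1 atm), 10% Pd/C, EtOAc, rt
Reagents that add atoms: none
Why: Catalytic hydrogenolysis of the benzyl ether is neutral and should leave the ketones and the tertiary ester intact; the alcohol is carried on at once to limit hemiketal formation with the activated ring carbonyls.

Step 7
Reactants: 13 cis-4-[(2R)-2-hydroxypropyl]-1-methyl-2,6-dioxocyclohexyl octadecanoate
Product: 14 cis-4-[(2R)-2-(formyloxy)propyl]-1-methyl-2,6-dioxocyclohexyl octadecanoate
Conditions: HCO2H, Ac2O (premixed, 50 °C); then 13, pyridine, CH2Cl2, 0 °C
Reagents that add atoms: acetic formic anhydride, CC(=O)OC=O (generated from formic acid, OC=O, and acetic anhydride, CC(=O)OC(C)=O)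
Why: Mixed-anhydride formylation transfers the more electrophilic formyl group to the only free hydroxyl under mild conditions, with retention at the carbinol carbon.

Step 8
Reactants: 14 cis-4-[(2R)-2-(formyloxy)propyl]-1-methyl-2,6-dioxocyclohexyl octadecanoate
Product: 16 (3R,4aS,7R)-3,7-dimethyl-6,8-dioxo-4,4a,5,6,7,8-hexahydro-3H-isochromen-7-yl octadecanoate, via lactol 15 (not isolated)
Conditions: TiCl4 (3 equiv), Bu3N (3.5 equiv), CH2Cl2 (0.01 M), −78 → −20 °C; 1 M HCl; then PPTS (cat.), 4 Å MS, PhMe, 50 °C
Reagents that add atoms: none
Why: Proposed new method: TiCl4 binds the ring carbonyls and Bu3N removes an α-proton reversibly, so the two diastereomeric titanium enolates (one on each ring CH2 of 14) interconvert, and one adds to the Ti-activated formyl carbon to give a six-membered titanium lactolate; acid work-up frees lactol 15, which loses water through the oxocarbenium ion and the acidic C8a–H to give the vinylogous ester 16. The closest known reactions are the Ti-mediated crossed Claisen formylation of ketones with alkyl formates and the group-selective intramolecular aldol cyclisations of 2,2-disubstituted cyclohexane-1,3-diones. Ring B closes in a favoured 6-(enolexo)-exo-trig mode, whereas the stearate could engage the ring only through disfavoured 5-(enolendo) closures. The new C4a centre is controlled by the (R)-C3 centre: in the cis-fused chair transition state the new bond is axial on the enolate ring and the tether equatorial, so the C4a–C5 bond is axial on nascent ring B, and only attack by the α-carbon that leaves the C3 methyl equatorial avoids a 1,3-diaxial contact with that bond, which puts C5 trans to the methyl (4aS). C7 is set in the same event, because the choice of α-carbon defines which carbonyl becomes C8, and the cis relation of acyloxy and side chain in 14 then makes C7 R. The step needs selectivity between the two diastereotopic α-methylenes; the substrate secures it through the C3 stereocentre, through the cis arrangement (tether equatorial, the smaller acyloxy group pseudo-axial), and through C4a staying sp3 so that no symmetric dienolate can erase the result.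

Step 9
Reactants: 16 (3R,4aS,7R)-3,7-dimethyl-6,8-dioxo-4,4a,5,6,7,8-hexahydro-3H-isochromen-7-yl octadecanoate
Product: 18 (3R,7R)-3,7-dimethyl-6,8-dioxo-4,6,7,8-tetrahydro-3H-isochromen-7-yl octadecanoate, via silyl enol ether 17 (not isolated)
Conditions: TMSOTf, Et3N, CH2Cl2, 0 °C; then Pd(OAc)2 (1.1 equiv), MeCN, rt
Reagents that add atoms: none
Why: Saegusa–Ito oxidation: soft enolisation can only give the C5=C6 silyl enol ether (C7 is quaternary, C8 is a vinylogous ester), and the derived C5 palladium enolate can only lose H-4a by β-hydride elimination, so C4a=C5 should be installed without touching C7 or C3.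

Compound list
1 | (R)-pent-4-en-2-ol | C[C@@H](O)CC=C | starting material
2 | (R)-4-(benzyloxy)pent-1-ene | C[C@@H](OCc1ccccc1)CC=C | intermediate
3 | ethyl vinyl ketone (pent-1-en-3-one) | CCC(=O)C=C | starting material
4 | (R,E)-7-(benzyloxy)oct-4-en-3-one | CCC(=O)/C=C/C[C@@H](C)OCc1ccccc1 | intermediate
5 | diethyl malonate | CCOC(=O)CC(=O)OCC | starting material
6 | diethyl 2-[(2R)-2-(benzyloxy)-6-oxooctan-4-yl]malonate (C4 epimers) | CCOC(=O)C(C(=O)OCC)C(C[C@@H](C)OCc1ccccc1)CC(=O)CC | intermediate (not isolated)
7 | ethyl 6-[(2R)-2-(benzyloxy)propyl]-3-methyl-2,4-dioxocyclohexane-1-carboxylate (as sodium enolate; ring centres undefined) | CCOC(=O)C1C(C[C@@H](C)OCc2ccccc2)CC(=O)C(C)C1=O | intermediate (not isolated)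
8 | 6-[(2R)-2-(benzyloxy)propyl]-3-methyl-2,4-dioxocyclohexane-1-carboxylic acid (ring centres undefined) | OC(=O)C1C(C[C@@H](C)OCc2ccccc2)CC(=O)C(C)C1=O | intermediate (not isolated)
9 | 5-[(2R)-2-(benzyloxy)propyl]-2-methylcyclohexane-1,3-dione (keto/enol tautomers) | CC1C(=O)CC(C[C@@H](C)OCc2ccccc2)CC1=O | intermediate
10 | cis-5-[(2R)-2-(benzyloxy)propyl]-2-hydroxy-2-methylcyclohexane-1,3-dione | O[C@]1(C)C(=O)C[C@H](C[C@@H](C)OCc2ccccc2)CC1=O | intermediate
11 | stearoyl chloride (octadecanoyl chloride) | CCCCCCCCCCCCCCCCCC(=O)Cl | starting material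
12 | cis-4-[(2R)-2-(benzyloxy)propyl]-1-methyl-2,6-dioxocyclohexyl octadecanoate | CCCCCCCCCCCCCCCCCC(=O)O[C@]1(C)C(=O)C[C@H](C[C@@H](C)OCc2ccccc2)CC1=O | intermediate
13 | cis-4-[(2R)-2-hydroxypropyl]-1-methyl-2,6-dioxocyclohexyl octadecanoate | CCCCCCCCCCCCCCCCCC(=O)O[C@]1(C)C(=O)C[C@H](C[C@@H](C)O)CC1=O | intermediate
14 | cis-4-[(2R)-2-(formyloxy)propyl]-1-methyl-2,6-dioxocyclohexyl octadecanoate | CCCCCCCCCCCCCCCCCC(=O)O[C@]1(C)C(=O)C[C@H](C[C@@H](C)OC=O)CC1=O | intermediate
15 | (3R,4aS,7R)-1-hydroxy-3,7-dimethyl-6,8-dioxooctahydro-1H-isochromen-7-yl octadecanoate (lactol; C1 and C8a undefined) | CCCCCCCCCCCCCCCCCC(=O)O[C@]1(C)C(=O)C[C@@H]2C[C@@H](C)OC(O)C2C1=O | intermediate (not isolated)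
16 | (3R,4aS,7R)-3,7-dimethyl-6,8-dioxo-4,4a,5,6,7,8-hexahydro-3H-isochromen-7-yl octadecanoate | CCCCCCCCCCCCCCCCCC(=O)O[C@]1(C)C(=O)C[C@@H]2C[C@@H](C)OC=C2C1=O | intermediate
17 | (3R,4aS,7R)-3,7-dimethyl-8-oxo-6-(trimethylsilyloxy)-4,4a,7,8-tetrahydro-3H-isochromen-7-yl octadecanoate | CCCCCCCCCCCCCCCCCC(=O)O[C@]1(C)C(O[Si](C)(C)C)=C[C@@H]2C[C@@H](C)OC=C2C1=O | intermediate (not isolated)
18 | (3R,7R)-3,7-dimethyl-6,8-dioxo-4,6,7,8-tetrahydro-3H-isochromen-7-yl octadecanoate | CCCCCCCCCCCCCCCCCC(=O)O[C@]1(C)C(=O)C=C2C[C@@H](C)OC=C2C1=O | target

Total step count: 9. Longest linear sequence: 9 steps (1 to 18).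

Steps most likely to fail

Step 8 (the proposed new method). The group selection between the two α-methylenes may be weak or run in the opposite sense, or C–C bond formation at the formate may be slow enough that intermolecular condensation or loss of the formyl group takes over. The fallback uses known chemistry and gives up the tether control. It sets out from alcohol 13, which with TMSOTf/Et3N (2.1 equiv, CH2Cl2, 0 °C) should give the O-silylated mono silyl enol ether F1 as a statistical mixture of the two arm isomers. Mukaiyama-type addition of F1 to trimethyl orthoformate (BF3·OEt2, CH2Cl2, −78 °C, aqueous work-up) should give the β-keto dimethyl acetal F2. Warming F2 with PPTS in toluene should bring about transacetalisation with the side-chain hydroxyl and β-elimination of methanol, to give 16 together with its arm isomer, the (3R,4aR,7S) compound F3. Because C3 is fixed, the two are diastereomers and should be separable by chromatography. The fallback returns to the route at 16.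

Step 4. Oxygen transfer to C2 may show poor facial selectivity, and the ketol may be lost by ring contraction on handling. The fallback replaces hydroxylation and acylation by a direct C–O acyloxylation. Stearoyl chloride 11 with aqueous H2O2/NaOH in Et2O at 0 °C should give distearoyl peroxide F4. The sodium enolate of dione 9 (NaH, THF, 0 °C) should then displace stearate from F4, a known α-acyloxylation of 1,3-dicarbonyl enolates by diacyl peroxides. The bulkier electrophile and later transition state are expected to sharpen the preference for the axial trajectory. After chromatographic removal of the trans isomer the fallback returns at 12, bypassing 10 and step 5.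

Step 9. Silylation at C6 may be incomplete or reverse to 16, and Pd(II) may bind the ring-B enol ether or over-oxidise ring B. The fallback sets out from 16 and uses selenoxide elimination. Kinetic deprotonation at C5 (LiHMDS, THF, −78 °C) and trapping with PhSeBr should give the α-phenylselanyl ketone F5. Oxidation (30% H2O2, pyridine, CH2Cl2, 0 °C → rt) should give the selenoxide F6, which undergoes syn-elimination towards H-4a; the C5 epimers of F5 can equilibrate by enolisation. The fallback returns at target 18.

Further compounds
F1 | step 8 | 1-methyl-2-oxo-6-(trimethylsilyloxy)-4-[(2R)-2-(trimethylsilyloxy)propyl]cyclohex-5-en-1-yl octadecanoate (acyloxy cis to side chain; formed with its arm isomer) | CCCCCCCCCCCCCCCCCC(=O)O[C@]1(C)C(=O)C[C@H](C[C@@H](C)O[Si](C)(C)C)C=C1O[Si](C)(C)C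
F2 | step 8 | cis-3-(dimethoxymethyl)-4-[(2R)-2-hydroxypropyl]-1-methyl-2,6-dioxocyclohexyl octadecanoate (C3 epimers; formed with its arm isomer) | CCCCCCCCCCCCCCCCCC(=O)O[C@]1(C)C(=O)C[C@H](C[C@@H](C)O)C(C(OC)OC)C1=O
F3 | step 8 | (3R,4aR,7S)-3,7-dimethyl-6,8-dioxo-4,4a,5,6,7,8-hexahydro-3H-isochromen-7-yl octadecanoate | CCCCCCCCCCCCCCCCCC(=O)O[C@@]1(C)C(=O)C[C@H]2C[C@@H](C)OC=C2C1=O
F4 | step 4 | dioctadecanoyl peroxide (distearoyl peroxide) | CCCCCCCCCCCCCCCCCC(=O)OOC(=O)CCCCCCCCCCCCCCCCC
F5 | step 9 | 5-(phenylselanyl) derivative of 16 (C5 epimers) | CCCCCCCCCCCCCCCCCC(=O)O[C@]1(C)C(=O)C([Se]c3ccccc3)[C@@H]2C[C@@H](C)OC=C2C1=O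
F6 | step 9 | selenoxide of F5 | CCCCCCCCCCCCCCCCCC(=O)O[C@]1(C)C(=O)C([Se](=O)c3ccccc3)[C@@H]2C[C@@H](C)OC=C2C1=O
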